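**Strategy.** The cyclohexene ring is cut across C1–C2 and C5–C6 (C1 bears the benzoyloxymethyl carbon C7, C2 is the vinylic CH, C3 the benzoate carbon). C2–C5 are the four carbons of furan, whose oxygen becomes O5; C1 and C6 are the alkene carbons of methyl (E)-4-oxopent-2-enoate. A catalytic enantioselective Diels–Alder reaction joins the two, making both bonds and the C5/C6 stereocentres in one operation. The rigid 7-oxanorbornene then directs exo-epoxidation (C3, C4), a Baeyer–Villiger step turns the endo acetyl into O6, and base-induced opening of the oxygen bridge unveils the C1=C2 alkene. Epoxide opening by benzoate at C3 completes the target.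

Key step: step 1

Assumption: catalyst binding at the ketone oxygen of 2 and the facial sense of the (R)-prolinol-derived catalyst are taken by analogy with its enone and acrylate cycloadditions; if the sense is opposite, the (S)-prolinol-derived catalyst is used with nothing else changed.

Step 1
Reactants: 1 furan; 2 methyl (E)-4-oxopent-2-enoate
Product: 3 methyl (1R,2S,3S,4S)-3-acetyl-7-oxabicyclo[2.2.1]hept-5-ene-2-carboxylate (ester exo, acetyl endo)
Conditions: furan (10 equiv), N-protonated (R)-3,3-diphenyl-1-(2-methylphenyl)tetrahydro-1H,3H-pyrrolo[1,2-c][1,3,2]oxazaborole, (CF3SO2)2N− salt (20 mol%), CH2Cl2, −78 to −60 °C; Et3N quench, cold filtration, used at once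
Reagents that add atoms: none
Why: The protonated oxazaborolidine binds the ketone oxygen of 2, lowers the LUMO of the E-alkene and lets furan add across its C2 and C5 positions in a concerted, asynchronous [4+2] cycloaddition that forms the C1–C2 and C5–C6 σ-bonds of the target together; C1–C2 is raised to the ring alkene only in step 4, when the oxygen bridge made here is opened. The closest known reaction type is the oxazaborolidinium-catalysed enantioselective Diels–Alder reaction of enones and acrylates, which includes furan as diene. The step closes the six-membered carbocycle in a suprafacial/suprafacial [4+2] mode and with it the temporary 7-oxabicyclo[2.2.1]heptene, whose bridge oxygen is the later O5. The trans relation of acetyl (C6) and ester (C1) follows from the E geometry of 2, the relation of C6 to the bridgeheads from the endo orientation of the catalyst-bound acetyl group, and the absolute configuration from shielding of one alkene face by an aryl group of the catalyst. The step needs endo-acetyl and facial selectivity and must outrun conjugate (Friedel–Crafts-type) addition of furan and cycloreversion; regiochemistry is no issue because furan is C2v-symmetric, ketone-directed binding should secure the endo mode, and low temperature, excess furan and immediate use of 3 should secure the rest.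

Step 2
Reactants: 3 methyl (1R,2S,3S,4S)-3-acetyl-7-oxabicyclo[2.2.1]hept-5-ene-2-carboxylate
Product: 5 methyl 7-endo-acetoxy-3,8-dioxatricyclo[3.2.1.0(2,4)]octane-6-exo-carboxylate (epoxide exo), via exo-epoxy ketone 4 (not isolated)
Conditions: CF3CO3H [from urea·H2O2 and (CF3CO)2O], Na2HPO4, CH2Cl2, 0 °C to rt
Reagents that add atoms: trifluoroperacetic acid, OOC(=O)C(F)(F)F
Why: Peracid (Prilezhaev) epoxidation of the strained alkene should occur from the exo face, syn to the oxygen bridge, which sets C3 and C4, and Baeyer–Villiger oxidation of the methyl ketone should proceed with migration of the secondary carbon C6 with retention, which places O6 endo, i.e. trans to the bridge oxygen; the phosphate buffer protects the epoxide from trifluoroacetic acid.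

Step 3
Reactants: 5 methyl 7-endo-acetoxy-3,8-dioxatricyclo[3.2.1.0(2,4)]octane-6-exo-carboxylate
Product: 6 methyl 7-endo-hydroxy-3,8-dioxatricyclo[3.2.1.0(2,4)]octane-6-exo-carboxylate
Conditions: K2CO3 (0.2 equiv), MeOH, 0 °C
Reagents that add atoms: none
Why: Base-catalysed transesterification (Zemplén-type methanolysis) should remove the acetyl group much faster than the hindered ester α-proton is abstracted, so that no acetate leaving group remains β to the ester when the enolate is formed in step 4; no stereocentre is created, and epimerisation at C1 is without consequence because C1 becomes trigonal.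

Step 4
Reactants: 6 methyl 7-endo-hydroxy-3,8-dioxatricyclo[3.2.1.0(2,4)]octane-6-exo-carboxylate
Product: 7 methyl (3S,4R,5R,6S)-3,4-epoxy-5,6-dihydroxycyclohex-1-ene-1-carboxylate
Conditions: LiN(SiMe3)2 (2.2 equiv), THF, −78 to −30 °C; aq. NH4Cl
Reagents that add atoms: none
Why: In this E1cB β-elimination, with O6 held as a non-leaving lithium alkoxide, the ester enolate at C1 should expel the strained bridging oxygen at C2, which creates the C1=C2 alkene and leaves that oxygen on C5 with unchanged configuration (trans to O6 and cis to the epoxide, so no Payne rearrangement can follow); this base-induced opening is known for 7-oxanorbornane-2-carboxylates, including their exo-epoxides.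

Step 5
Reactants: 7 methyl (3S,4R,5R,6S)-3,4-epoxy-5,6-dihydroxycyclohex-1-ene-1-carboxylate
Product: 8 (3S,4R,5R,6S)-3,4-epoxy-1-(hydroxymethyl)cyclohex-1-ene-5,6-diol
Conditions: i-Bu2AlH (5 equiv), CH2Cl2/THF, −78 °C; aq. potassium sodium tartrate
Reagents that add atoms: none
Why: 1,2-Reduction of the conjugated ester by the aluminium hydride at low temperature should give the allylic alcohol (two equivalents are consumed by the free hydroxyls) while the epoxide reacts more slowly; no stereocentre is affected.

Step 6
Reactants: 8 (3S,4R,5R,6S)-3,4-epoxy-1-(hydroxymethyl)cyclohex-1-ene-5,6-diol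
Product: 9 [(3S,4R,5R,6S)-3,4-epoxy-5,6-dihydroxycyclohex-1-en-1-yl]methyl benzoate
Conditions: BzCl (1.05 equiv), 2,4,6-collidine, CH2Cl2, −40 °C
Reagents that add atoms: benzoyl chloride, O=C(Cl)c1ccccc1
Why: In this kinetically selective O-acylation, one equivalent of benzoyl chloride with a hindered pyridine base at low temperature should esterify the unhindered primary allylic hydroxyl in preference to the two secondary ones.

Step 7
Reactants: 9 [(3S,4R,5R,6S)-3,4-epoxy-5,6-dihydroxycyclohex-1-en-1-yl]methyl benzoate
Product: 10 [(3R,4R,5R,6S)-3-(benzoyloxy)-4,5,6-trihydroxycyclohex-1-en-1-yl]methyl benzoate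
Conditions: PhCO2H (2 equiv), Ti(OiPr)4 (1.5 equiv), CH2Cl2, rt; aq. tartaric acid
Reagents that add atoms: benzoic acid, O=C(O)c1ccccc1
Why: In this titanium-alkoxide-assisted opening of a 2,3-epoxy alcohol by a carboxylic acid, coordination through O5 should direct benzoate to C3, which is also the allylic position, with SN2 inversion, so that the C3 benzoate ends trans to the C4 hydroxyl while C4, C5 and C6 keep their configuration.

**Compound list**
1 | furan | c1ccoc1 | starting material
2 | methyl (E)-4-oxopent-2-enoate | COC(=O)/C=C/C(C)=O | starting material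
3 | methyl (1R,2S,3S,4S)-3-acetyl-7-oxabicyclo[2.2.1]hept-5-ene-2-carboxylate (2-exo ester, 3-endo acetyl) | COC(=O)[C@@H]1[C@H]2C=C[C@H](O2)[C@H]1C(C)=O | intermediate
4 | methyl 7-endo-acetyl-3,8-dioxatricyclo[3.2.1.0(2,4)]octane-6-exo-carboxylate (exo-epoxide of 3, not isolated) | COC(=O)[C@@H]1[C@H]2[C@@H]3O[C@@H]3[C@H](O2)[C@H]1C(C)=O | intermediate
5 | methyl 7-endo-acetoxy-3,8-dioxatricyclo[3.2.1.0(2,4)]octane-6-exo-carboxylate (epoxide oxygen syn to the oxygen bridge) | COC(=O)[C@@H]1[C@H]2[C@@H]3O[C@@H]3[C@H](O2)[C@H]1OC(C)=O | intermediate
6 | methyl 7-endo-hydroxy-3,8-dioxatricyclo[3.2.1.0(2,4)]octane-6-exo-carboxylate | COC(=O)[C@@H]1[C@H]2[C@@H]3O[C@@H]3[C@H](O2)[C@H]1O | intermediate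
7 | methyl (3S,4R,5R,6S)-3,4-epoxy-5,6-dihydroxycyclohex-1-ene-1-carboxylate (epoxide cis to 5-OH; 5-OH and 6-OH trans) | COC(=O)C1=C[C@@H]2O[C@@H]2[C@H](O)[C@H]1O | intermediate
8 | (3S,4R,5R,6S)-3,4-epoxy-1-(hydroxymethyl)cyclohex-1-ene-5,6-diol | OCC1=C[C@@H]2O[C@@H]2[C@H](O)[C@H]1O | intermediate
9 | [(3S,4R,5R,6S)-3,4-epoxy-5,6-dihydroxycyclohex-1-en-1-yl]methyl benzoate | O=C(OCC1=C[C@@H]2O[C@@H]2[C@H](O)[C@H]1O)c1ccccc1 | intermediate
10 | [(3R,4R,5R,6S)-3-(benzoyloxy)-4,5,6-trihydroxycyclohex-1-en-1-yl]methyl benzoate (CNP0178138.1) | O=C(OCC1=C[C@@H](OC(=O)c2ccccc2)[C@H](O)[C@H](O)[C@H]1O)c1ccccc1 | target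

**Totals.** Total step count: 7. Longest linear sequence: 7 steps (from 1 and 2).

**Steps most likely to fail**

Step 1. The cycloaddition may show poor facial or endo/exo discrimination (for example if the catalyst binds the ester oxygen instead of the ketone oxygen), or furan may add in a conjugate, Friedel–Crafts-type manner. The fallback sets out from 1 and 2 and comes back at 6. The cycloaddition is run without a chiral catalyst (neat furan, ZnI2 (cat.), 0 °C, or high pressure), and the endo-acetyl adduct is separated from its exo-acetyl isomer as the racemate, i.e. 3 together with its mirror image ent-3 F1. The oxidation of step 2 then gives, through the unisolated epoxy ketone 4 and its mirror image ent-4 F2, the racemic acetate, i.e. 5 together with ent-5 F3. An enantioselective enzymatic hydrolysis (Candida antarctica lipase B or Pseudomonas cepacia lipase, phosphate buffer pH 7, enzyme chosen by screening) should then cleave the acetate of 5 only, giving 6 and leaving F3 to be separated.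

Step 4. The hindered C1–H may be enolised incompletely, or the strongly basic medium may deprotonate the γ-position of the epoxy enoate product and lead to aromatisation. The fallback sets out from 6 and comes back at 8. The ester of 6 is reduced first (i-Bu2AlH, CH2Cl2, −78 °C) to [7-endo-hydroxy-3,8-dioxatricyclo[3.2.1.0(2,4)]oct-6-exo-yl]methanol F4. Selective oxidation of its primary alcohol (TEMPO (cat.), PhI(OAc)2, CH2Cl2) gives 7-endo-hydroxy-3,8-dioxatricyclo[3.2.1.0(2,4)]octane-6-exo-carbaldehyde F5. Its far more acidic α-proton allows the bridge to be opened with Et3N at 0 °C, giving (3S,4R,5R,6S)-3,4-epoxy-5,6-dihydroxycyclohex-1-ene-1-carbaldehyde F6. Luche reduction (NaBH4, CeCl3·7H2O, MeOH, −40 °C) then gives 8, so no ester enolate or amide base is needed.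

Step 6. The secondary hydroxyls may be acylated as well, or the acyl group may migrate. The fallback sets out from 8 and comes back at 9. Instead of acyl transfer, the primary allylic alcohol itself is activated in a Mitsunobu esterification (PhCO2H, PPh3, diisopropyl azodicarboxylate, THF, 0 °C), in which the less hindered primary carbinol should react first; no new compound is made.

Further compounds
F1 | step 1 | methyl (1S,2R,3R,4R)-3-acetyl-7-oxabicyclo[2.2.1]hept-5-ene-2-carboxylate (ent-3) | COC(=O)[C@H]1[C@@H]2C=C[C@@H](O2)[C@@H]1C(C)=O
F2 | step 1 | ent-4, mirror image of the exo-epoxy ketone (not isolated) | COC(=O)[C@H]1[C@@H]2[C@H]3O[C@H]3[C@@H](O2)[C@@H]1C(C)=O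
F3 | step 1 | ent-5, mirror image of the epoxy acetate | COC(=O)[C@H]1[C@@H]2[C@H]3O[C@H]3[C@@H](O2)[C@@H]1OC(C)=O
F4 | step 4 | [7-endo-hydroxy-3,8-dioxatricyclo[3.2.1.0(2,4)]oct-6-exo-yl]methanol | OC[C@@H]1[C@H]2[C@@H]3O[C@@H]3[C@H](O2)[C@H]1O
F5 | step 4 | 7-endo-hydroxy-3,8-dioxatricyclo[3.2.1.0(2,4)]octane-6-exo-carbaldehyde | O=C[C@@H]1[C@H]2[C@@H]3O[C@@H]3[C@H](O2)[C@H]1O
F6 | step 4 | (3S,4R,5R,6S)-3,4-epoxy-5,6-dihydroxycyclohex-1-ene-1-carbaldehyde | O=CC1=C[C@@H]2O[C@@H]2[C@H](O)[C@H]1O
F0 | step 6 | none | none
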